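## Structural features

Mulberrofuran V (18) is a 2-arylbenzofuran. Ring A (the benzo ring) is fused to the furan ring and carries a free hydroxyl on C6, and the furan C2 is bonded to C1′ of a pentasubstituted phenyl ring B. Ring B carries 3-methylbut-2-enyl (prenyl) groups on C2′ and C6′, hydroxyls on C3′ and C5′, and its only hydrogen on C4′, so the C2–C1′ bond is flanked on both sides by prenyl groups. The target has no stereocentre and no stereogenic double bond, since both side-chain alkenes end in CMe2. The only stereocentres in the plan are three contiguous sp3 carbons of a ring-B precursor, and all three are erased on aromatisation. The fragile elements are the two ortho-prenylphenol units (chromans under acid, chromenes under oxidants), the electron-rich resorcinol and benzofuran, and the trisubstituted alkenes, which rule out hydrogenolysis and strong electrophiles. The real difficulty is regiochemical and steric: both prenyl groups must sit on the hindered carbons next to the biaryl bond, not on C4′ between the oxygens, where direct electrophilic or metalation chemistry would put them. The key step exploits ring B being a 5-aryl-4,6-dialkylresorcinol, the aromatised form of a 5-aryl-4,6-dialkylcyclohexane-1,3-dione: C3′ and C5′ are the carbonyl carbons, C4′ is the methylene between them, and C1′, C2′ and C6′ arrive already substituted from an enone and a malonate.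

## Logic of the disconnections

18 to 17. The O–CH2 bond of the acetal on the C6 oxygen of ring A is cut. The oxygen has to stay masked through every basic step, because its phenoxide would donate through ring A and the furan into C2 and deactivate the conjugate acceptor. Nothing is gained in skeleton. The demand on the forward step is an acetal cleavage that does not protonate the prenyl alkenes of the ortho-prenylphenols.

17 to 14 (through 15 and 16). No skeletal bond is cut. Two hydrogens are added back to ring B and its two phenols are written as ketones. This turns a hexasubstituted benzene into an aliphatic ring that enolate chemistry can assemble with every substituent position fixed. The forward step must be a dehydrogenation that spares two trisubstituted alkenes, the benzofuran and the resorcinol it produces.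

14 to 13. An ethoxycarbonyl group is added to C2′ (C2′–CO2Et bond). It makes C2′ a stabilised nucleophile and supplies the electrophilic carbon that becomes C3′. The simplification is that ring B can now be opened into two acyclic pieces. The forward step has to remove the ester from a quaternary carbon under neutral conditions.

13 to 9 and 11 (through 12). The bonds C1′–C2′ and C3′–C4′ are cut. This is the strategic cut: it opens ring B into a four-carbon piece (C1′, C6′, C5′, C4′) that already carries the benzofuran and one prenyl group, and a two-carbon piece (C2′, C3′) that carries the other. The forward step must join a tertiary carbanion to the β-carbon of an α-branched acceptor and then close the ring before the first bond reverts.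

9 to 5 and 8. The C1′=C6′ double bond is cut by carbonyl olefination logic. This separates the heteroaromatic aldehyde from a small, prenylated ketophosphonate. The forward step is an olefination with a hindered, α-branched stabilised anion. Its alkene geometry does not matter.

8 to 6 and 7, and 11 to 10 and 7. In each case the CH2–C bond between a prenyl group and an activated methine is cut (the future C6′–CH2 and C2′–CH2 bonds). Both prenyl groups then come from the same allylic bromide and are attached where regiochemistry cannot be in doubt. The forward steps must stop at monoalkylation.

5 to 2 (through 3 and 4), and 2 to 1. The C2–C1′ bond is cut as a formylation of the benzofuran C2, then the O–CH2 bond of the acetal is cut. The hindered aryl–heteroaryl bond of the target is thus made as a simple C2–CHO bond, long before its neighbours become crowded. The forward step needs lithiation at C2 in preference to C7.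

## Other disconnections considered

Alternative 1: The cut is at the two aryl–CH2 bonds C2′–CH2 and C6′–CH2, traced back to the two O–CMe2 bonds of the bis(tertiary allyl) ether A1. In the forward step A1 would be heated, or treated with Eu(fod)3 at lower temperature. Each ether would undergo an aromatic Claisen [3,3] shift with allylic inversion, placing a prenyl group on an ortho carbon and freeing a phenol, to give A2.
- In its favour: both rings stay aromatic throughout, so no oxidation-level adjustment of ring B is needed, and on this point it is better than the chosen plan. Its last step would be a fluoride desilylation rather than an acid treatment, which is also better for the ortho-prenylphenols. The biaryl bond would be made while ring B is still unhindered.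
- Against it here: each ether oxygen has two ortho carbons, the wanted C2′/C6′ next to the benzofuran and the unwanted C4′ between the oxygens, and the wanted one is the more crowded. Tertiary allyl aryl ethers can also lose the allyl group by ionisation at Claisen temperatures. The product phenols can close onto their new prenyl groups under heat or Lewis acid. The tertiary ethers of A1 themselves cost extra operations.
- Comparison: the mechanism is pericyclic and neutral, against anionic in the chosen plan. The chosen plan fixes both prenyl positions by construction, whereas this route depends on a site selectivity that the substrate does not guarantee. The step count should be about equal.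

Alternative 2: The cut is at C3–C3a and O1–C7a, so the furan ring is opened. Ring B comes as the methyl ketone A3 and ring A as the bromo-iodoarene A4. In the forward step, Pd2(dba)3, DPEphos and Cs2CO3 would arylate the ketone enolate at the C–I bond and then couple the enolate oxygen at the C–Br bond to give A5.
- In its favour: it is convergent, it makes the furan ring and the ring-A connection in one catalytic operation, and it needs no dehydrogenation. If A3 were in hand, the endgame would be shorter than in the chosen plan, which counts as better on that stretch. The regiochemistry on ring A is settled by the different reactivity of iodide and bromide.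
- Against it here: the hard part is moved, not removed. A3 is a fully substituted ring B with an acetyl group between two prenyl groups, and making it raises the same problem of placing prenyls at the flanked positions rather than at C4′. The O-arylation has to occur next to a di-ortho-substituted aryl group. Three acetal groups would have to be removed by acid in the presence of two ortho-prenylphenols, against one in the chosen plan.
- Comparison: two palladium-catalysed bond formations on a preformed ring B, against anionic construction of ring B. The chosen plan solves the ring-B substitution pattern inside its key step, while this one needs a separate solution before its key step, so its overall step count is expected to be higher.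

Alternative 3: The cut removes three bonds at ring B: C2′–CH2, C6′–CH2 and C1′–C2. The forward step is a Catellani reaction of the aryl iodide A6, two equivalents of the alkyl iodide A7 and the benzofuranylboronate A8 under Pd(OAc)2, a triarylphosphine, norbornene and Cs2CO3. Both ortho positions would be alkylated through a palladacycle and a tetravalent palladium intermediate, norbornene would be extruded, and a Suzuki termination at the ipso carbon would give A9.
- In its favour: it is the most convergent of the four, forming three skeletal bonds in one operation against two in the chosen key step, which is better. The ipso/ortho logic fixes the ring-B pattern unambiguously, which equals the chosen plan. The three components are each one or two steps from commercial materials.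
- Against it here: both ortho C–H positions of A6 are flanked by meta alkoxy groups, the least favourable situation for ortho alkylation in this chemistry. The terminating coupling must join a di-ortho-alkylated arylpalladium to a 2-heteroarylboronate that is prone to protodeboronation. The side chains arrive as silyloxyethyl arms, so each needs desilylation, oxidation to a sensitive arylacetaldehyde level and Wittig isopropylidenation, followed by removal of three acetals.
- Comparison: the chosen plan brings both prenyl groups in intact and needs three steps after its key step. This route needs at least four, two of them on both arms at once. The chosen plan is weaker in redox economy and in convergence of the key step.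

Key step: step 6

Remark on the chemistry: 12, 13, 14 and 15 are carried as diastereomer mixtures because all their stereocentres end as aromatic carbons. Simple enolate or phenoxide salts are treated as forms of their parent compounds and carry no number of their own.

## Route

Step 1
Reactants: 1 benzofuran-6-ol
Product: 2 6-(methoxymethoxy)benzofuran
Conditions: NaH, DMF, 0 °C; MOMCl, 0 °C to rt
Reagents that add atoms: chloromethyl methyl ether, COCCl
Why: Williamson-type O-alkylation of the sodium phenoxide by the α-chloro ether; the acetal should survive every base used later and keeps the C6 oxygen from acting as a phenoxide donor towards C2.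

Step 2
Reactants: 2 6-(methoxymethoxy)benzofuran
Product: 5 6-(methoxymethoxy)benzofuran-2-carbaldehyde, via 2-lithio-6-(methoxymethoxy)benzofuran 3 (not isolated), via lithium hemiaminal alkoxide 4 (not isolated)
Conditions: n-BuLi (1.05 equiv), THF, −78 °C; DMF, −78 to 0 °C; H2O
Reagents that add atoms: N,N-dimethylformamide, CN(C)C=O (formyl carbon and oxygen); n-butyllithium, [Li]CCCC (lithium of 3 and 4 only)
Why: α-Lithiation of benzofuran at C2, its kinetically most acidic C–H, followed by formylation with DMF through the tetrahedral adduct 4, which collapses to the aldehyde on quenching; low temperature and a minimal excess of base should keep metalation away from C7 between the two oxygens.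

Step 3
Reactants: 6 diethyl (2-oxopropyl)phosphonate; 7 1-bromo-3-methylbut-2-ene
Product: 8 diethyl (6-methyl-2-oxohept-5-en-3-yl)phosphonate (racemic)
Conditions: NaH (1.0 equiv), THF, 0 °C; 7 (0.95 equiv), 0 °C to rt
Reagents that add atoms: 1-bromo-3-methylbut-2-ene (compound 7), CC(C)=CCBr
Why: The monoanion of the β-ketophosphonate should undergo SN2 C-alkylation at the carbon between phosphorus and carbonyl with the primary allylic bromide; a slight deficit of bromide limits dialkylation, and the new stereocentre is lost in step 4.

Step 4
Reactants: 5 6-(methoxymethoxy)benzofuran-2-carbaldehyde; 8 diethyl (6-methyl-2-oxohept-5-en-3-yl)phosphonate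
Product: 9 (E)-4-[6-(methoxymethoxy)benzofuran-2-yl]-3-(3-methylbut-2-enyl)but-3-en-2-one
Conditions: 8 (1.2 equiv), NaH (1.1 equiv), THF, 0 °C; 5, rt to 60 °C
Reagents that add atoms: none
Why: Horner–Wadsworth–Emmons olefination of a non-enolisable heteroaryl aldehyde with a stabilised ketophosphonate anion; reversible addition should favour the E alkene (aryl anti to acetyl), and any Z isomer would converge on the same product in step 6.

Step 5
Reactants: 10 diethyl malonate; 7 1-bromo-3-methylbut-2-ene
Product: 11 diethyl 2-(3-methylbut-2-enyl)malonate
Conditions: 10 (1.5 equiv), NaH (1.0 equiv), THF, 0 °C; 7 (1.0 equiv), 0 °C to rt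
Reagents that add atoms: 1-bromo-3-methylbut-2-ene (compound 7), CC(C)=CCBr
Why: Classical malonic ester SN2 alkylation; the excess of malonate should suppress the dialkylated product and is removed by distillation.

Step 6
Reactants: 9 (E)-4-[6-(methoxymethoxy)benzofuran-2-yl]-3-(3-methylbut-2-enyl)but-3-en-2-one; 11 diethyl 2-(3-methylbut-2-enyl)malonate
Product: 13 ethyl 2-[6-(methoxymethoxy)benzofuran-2-yl]-1,3-bis(3-methylbut-2-enyl)-4,6-dioxocyclohexane-1-carboxylate (mixture of diastereomers), via open-chain Michael adduct 12 (not isolated)
Conditions: 11 (1.2 equiv), NaOEt (1.3 equiv), EtOH, rt; 9, rt to reflux; AcOH, 0 °C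
Reagents that add atoms: none
Why: Ethoxide turns 11 into its sodium enolate, which adds to the β-carbon of 9 (Michael addition) to form C1′–C2′ and the keto diester 12; proton exchange then gives the methyl-ketone enolate of 12, which attacks one ester carbonyl in an intramolecular Claisen condensation, forming C3′–C4′ and expelling ethoxide. The closest known reaction type is the dimedone-type annulation of a malonate with an enone to a cyclohexane-1,3-dione. The one ring closes in the 6-(enolendo)-exo-trig mode, with both enolate carbons inside the new ring and the ester C=O outside it, a favourable mode for six-membered rings. Three stereocentres arise (C1, C2 and C3 of 13) under no control beyond equilibration by ethoxide, and none is needed because all three become aromatic carbons. The step needs 1,4- rather than 1,2-addition and closure through the methyl rather than the methine α-carbon: the soft malonate anion adds conjugatively, and only the methyl enolate can reach an ester through a six-membered transition state (the methine enolate would have to form a four-membered ring). The addition of a tertiary carbanion to an α-branched enone is reversible and sterically uphill, but ring closure followed by deprotonation of the acidic C5 methylene of 13 should remove 12 from the equilibrium. The matched ethyl ester and ethoxide exclude transesterification, the prenyl methylene on the enone is cross-conjugated to the carbonyl and so not appreciably acidic, and the final acidification with acetic acid keeps the acetal and the alkenes away from strong acid.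

Step 7
Reactants: 13 ethyl 2-[6-(methoxymethoxy)benzofuran-2-yl]-1,3-bis(3-methylbut-2-enyl)-4,6-dioxocyclohexane-1-carboxylate
Product: 14 5-[6-(methoxymethoxy)benzofuran-2-yl]-4,6-bis(3-methylbut-2-enyl)cyclohexane-1,3-dione (mixture of diastereomers)
Conditions: LiCl (3 equiv), H2O (2 equiv), DMSO, 140–150 °C
Reagents that add atoms: none
Why: Krapcho dealkoxycarbonylation: chloride dealkylates the ethyl ester of the quaternary β-keto ester, the carboxylate loses CO2 and the resulting enolate is protonated; the near-neutral medium should leave the acetal and both prenyl groups untouched, and the stereocentres remain an irrelevant mixture.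

Step 8
Reactants: 14 5-[6-(methoxymethoxy)benzofuran-2-yl]-4,6-bis(3-methylbut-2-enyl)cyclohexane-1,3-dione
Product: 17 5-[6-(methoxymethoxy)benzofuran-2-yl]-4,6-bis(3-methylbut-2-enyl)benzene-1,3-diol, via bis(trimethylsilyl) dienol ether 15 (not isolated), via mono(trimethylsilyl) aryl ether 16 (not isolated)
Conditions: LiN(iPr)2 (2.3 equiv), THF–DMPU, −78 to 0 °C; Me3SiCl (2.6 equiv), −78 °C to rt; crude 15, Pd(OAc)2 (1.05 equiv), MeCN, rt; aq. NH4Cl, THF, rt
Reagents that add atoms: chlorotrimethylsilane, C[Si](C)(C)Cl (silyl groups of 15 and 16 only, absent from 17)
Why: Double O-silylation of the dione dianion gives the 1,3-bis(silyloxy)cyclohexa-1,3-diene 15; Saegusa–Ito oxidation then palladates its terminal, doubly oxygen-activated carbon, and β-hydride elimination of the ring hydrogen on the aryl-bearing carbon gives a cross-conjugated dienone that tautomerises at once to the phenol 16. Mild aqueous work-up removes the remaining aryl silyl ether; stoichiometric Pd(OAc)2 at room temperature should be consumed by the electron-rich dienol ether before it can engage the trisubstituted alkenes.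

Step 9
Reactants: 17 5-[6-(methoxymethoxy)benzofuran-2-yl]-4,6-bis(3-methylbut-2-enyl)benzene-1,3-diol
Product: 18 mulberrofuran V, 5-(6-hydroxybenzofuran-2-yl)-4,6-bis(3-methylbut-2-enyl)benzene-1,3-diol
Conditions: HCl (aq. 3 M, substoichiometric), MeOH, rt to 40 °C, stopped at full conversion
Reagents that add atoms: none
Why: Acid-catalysed methanolysis of the aryl methoxymethyl acetal through an oxocarbenium ion; the acetal oxygens are protonated far more readily than the trisubstituted alkenes, so the protecting group should leave before the ortho-prenylphenols can close to chromans, and no stereocentre is involved.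

## Compound list

1 | benzofuran-6-ol | Oc1ccc2ccoc2c1 | starting material
2 | 6-(methoxymethoxy)benzofuran | COCOc1ccc2ccoc2c1 | intermediate
3 | [6-(methoxymethoxy)benzofuran-2-yl]lithium | [Li]c1cc2ccc(OCOC)cc2o1 | intermediate (not isolated)
4 | lithium (dimethylamino)[6-(methoxymethoxy)benzofuran-2-yl]methanolate (racemic) | CN(C)C([O-])c1cc2ccc(OCOC)cc2o1.[Li+] | intermediate (not isolated)
5 | 6-(methoxymethoxy)benzofuran-2-carbaldehyde | O=Cc1cc2ccc(OCOC)cc2o1 | intermediate
6 | diethyl (2-oxopropyl)phosphonate | CCOP(=O)(CC(C)=O)OCC | starting material
7 | 1-bromo-3-methylbut-2-ene | CC(C)=CCBr | starting material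
8 | diethyl (6-methyl-2-oxohept-5-en-3-yl)phosphonate (racemic) | CCOP(=O)(OCC)C(CC=C(C)C)C(C)=O | intermediate
9 | (E)-4-[6-(methoxymethoxy)benzofuran-2-yl]-3-(3-methylbut-2-enyl)but-3-en-2-one | CC(=O)/C(CC=C(C)C)=C/c1cc2ccc(OCOC)cc2o1 | intermediate
10 | diethyl malonate | CCOC(=O)CC(=O)OCC | starting material
11 | diethyl 2-(3-methylbut-2-enyl)malonate | CCOC(=O)C(CC=C(C)C)C(=O)OCC | intermediate
12 | diethyl 2-{2-acetyl-1-[6-(methoxymethoxy)benzofuran-2-yl]-5-methylhex-4-enyl}-2-(3-methylbut-2-enyl)malonate (mixture of diastereomers) | CCOC(=O)C(CC=C(C)C)(C(=O)OCC)C(c1cc2ccc(OCOC)cc2o1)C(CC=C(C)C)C(C)=O | intermediate (not isolated)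
13 | ethyl 2-[6-(methoxymethoxy)benzofuran-2-yl]-1,3-bis(3-methylbut-2-enyl)-4,6-dioxocyclohexane-1-carboxylate (mixture of diastereomers) | CCOC(=O)C1(CC=C(C)C)C(=O)CC(=O)C(CC=C(C)C)C1c1cc2ccc(OCOC)cc2o1 | intermediate
14 | 5-[6-(methoxymethoxy)benzofuran-2-yl]-4,6-bis(3-methylbut-2-enyl)cyclohexane-1,3-dione (mixture of diastereomers) | CC(C)=CCC1C(=O)CC(=O)C(CC=C(C)C)C1c1cc2ccc(OCOC)cc2o1 | intermediate
15 | 2-[2,6-bis(3-methylbut-2-enyl)-3,5-bis(trimethylsilyloxy)cyclohexa-2,4-dien-1-yl]-6-(methoxymethoxy)benzofuran (mixture of diastereomers) | C[Si](C)(C)OC1=CC(O[Si](C)(C)C)=C(CC=C(C)C)C(c2cc3ccc(OCOC)cc3o2)C1CC=C(C)C | intermediate (not isolated)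
16 | 5-[6-(methoxymethoxy)benzofuran-2-yl]-4,6-bis(3-methylbut-2-enyl)-3-(trimethylsilyloxy)phenol | COCOc1ccc2cc(-c3c(CC=C(C)C)c(O)cc(O[Si](C)(C)C)c3CC=C(C)C)oc2c1 | intermediate (not isolated)
17 | 5-[6-(methoxymethoxy)benzofuran-2-yl]-4,6-bis(3-methylbut-2-enyl)benzene-1,3-diol | COCOc1ccc2cc(-c3c(CC=C(C)C)c(O)cc(O)c3CC=C(C)C)oc2c1 | intermediate
18 | mulberrofuran V, 5-(6-hydroxybenzofuran-2-yl)-4,6-bis(3-methylbut-2-enyl)benzene-1,3-diol | CC(C)=CCc1c(O)cc(O)c(CC=C(C)C)c1-c1cc2ccc(O)cc2o1 | target

## Step count and least certain steps

Total: 9 steps. Longest linear sequence: 7 steps (1 to 2 to 5 to 9 to 13 to 14 to 17 to 18; steps 1, 2, 4, 6, 7, 8 and 9). Steps 3 and 5 are one-step side branches.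

Step 6 (key step). The most likely failure is stalling of the conjugate addition. Joining a tertiary malonate carbanion to the β-carbon of an α-branched, β-heteroaryl enone creates a quaternary carbon next to a tertiary one, so reversal may outrun ring closure, and long heating in ethoxide gives the methyl enolate of 9 time to self-condense. The fallback sets out from 9 and uses the unsubstituted malonate 10, a much less hindered donor, under the same NaOEt/EtOH conditions. This should give ethyl 2-[6-(methoxymethoxy)benzofuran-2-yl]-3-(3-methylbut-2-enyl)-4,6-dioxocyclohexane-1-carboxylate F1. Its dianion (LiN(iPr)2, 2.2 equiv, THF, −78 to 0 °C) should then be alkylated with 7 at the ester-bearing carbon, the last-formed and most basic carbanion site, which comes back to the route at 13.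

Step 8. The most likely failure is loss of regiocontrol in the β-hydride elimination, towards the prenyl methylene instead of the ring C–H, which would pull the side-chain alkene into conjugation. Oxypalladation of a prenyl alkene by the newly formed ortho-prenylphenol is a second hazard if divalent palladium lingers. The fallback avoids palladium. It sets out from 14, which is silylated with tert-butyldimethylsilyl triflate and Et3N in CH2Cl2 to 2-[3,5-bis(tert-butyldimethylsilyloxy)-2,6-bis(3-methylbut-2-enyl)cyclohexa-2,4-dien-1-yl]-6-(methoxymethoxy)benzofuran F2. This cyclohexadiene is aromatised by hydride abstraction with DDQ buffered by 2,4,6-collidine in toluene at 0 °C to 2-[3,5-bis(tert-butyldimethylsilyloxy)-2,6-bis(3-methylbut-2-enyl)phenyl]-6-(methoxymethoxy)benzofuran F3, in which both phenols stay masked against the oxidant. Desilylation with TBAF in THF at 0 °C comes back to the route at 17.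

Step 9. The most likely failure is acid-catalysed hydroalkoxylation, in which a ring-B hydroxyl closes onto its protonated prenyl neighbour while the acetal is being cleaved; the risk grows with contact time and temperature. The fallback masks the nucleophiles and avoids protic acid. It sets out from 17, which is acetylated (Ac2O, pyridine) to 5-[6-(methoxymethoxy)benzofuran-2-yl]-4,6-bis(3-methylbut-2-enyl)-1,3-phenylene diacetate F4. The acetal is removed under aprotic conditions with ZnBr2 and propane-1-thiol in CH2Cl2 at 0 °C to give 5-(6-hydroxybenzofuran-2-yl)-4,6-bis(3-methylbut-2-enyl)-1,3-phenylene diacetate F5. Methanolysis of the acetates with K2CO3 in MeOH comes back to the route at 18.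

Step 4. The most likely failure is incomplete olefination, because the α-branched phosphonate anion is hindered and adds reversibly to an electron-rich heteroaryl aldehyde; mixed alkene geometry would be harmless. The fallback builds the enone in a different order and sets out from 5. A Morita–Baylis–Hillman reaction with but-3-en-2-one and DABCO should give 3-{hydroxy[6-(methoxymethoxy)benzofuran-2-yl]methyl}but-3-en-2-one F6. Acetylation (Ac2O, DMAP) gives [6-(methoxymethoxy)benzofuran-2-yl](3-oxobut-1-en-2-yl)methyl acetate F7. SN2′ displacement of the allylic acetate by (2-methylprop-1-enyl)magnesium bromide with catalytic CuBr·SMe2 in THF at −78 °C creates the prenyl group and the trisubstituted alkene together and comes back to the route at 9.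

## Further compounds

F1 | step 6 | ethyl 2-[6-(methoxymethoxy)benzofuran-2-yl]-3-(3-methylbut-2-enyl)-4,6-dioxocyclohexane-1-carboxylate (mixture of diastereomers) | CCOC(=O)C1C(=O)CC(=O)C(CC=C(C)C)C1c1cc2ccc(OCOC)cc2o1
F2 | step 8 | 2-[3,5-bis(tert-butyldimethylsilyloxy)-2,6-bis(3-methylbut-2-enyl)cyclohexa-2,4-dien-1-yl]-6-(methoxymethoxy)benzofuran (mixture of diastereomers) | CC(C)(C)[Si](C)(C)OC1=CC(O[Si](C)(C)C(C)(C)C)=C(CC=C(C)C)C(c2cc3ccc(OCOC)cc3o2)C1CC=C(C)C
F3 | step 8 | 2-[3,5-bis(tert-butyldimethylsilyloxy)-2,6-bis(3-methylbut-2-enyl)phenyl]-6-(methoxymethoxy)benzofuran | COCOc1ccc2cc(-c3c(CC=C(C)C)c(O[Si](C)(C)C(C)(C)C)cc(O[Si](C)(C)C(C)(C)C)c3CC=C(C)C)oc2c1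
F4 | step 9 | 5-[6-(methoxymethoxy)benzofuran-2-yl]-4,6-bis(3-methylbut-2-enyl)-1,3-phenylene diacetate | COCOc1ccc2cc(-c3c(CC=C(C)C)c(OC(C)=O)cc(OC(C)=O)c3CC=C(C)C)oc2c1
F5 | step 9 | 5-(6-hydroxybenzofuran-2-yl)-4,6-bis(3-methylbut-2-enyl)-1,3-phenylene diacetate | CC(=O)Oc1cc(OC(C)=O)c(CC=C(C)C)c(-c2cc3ccc(O)cc3o2)c1CC=C(C)C
F6 | step 4 | 3-{hydroxy[6-(methoxymethoxy)benzofuran-2-yl]methyl}but-3-en-2-one (racemic) | CC(=O)C(=C)C(O)c1cc2ccc(OCOC)cc2o1
F7 | step 4 | [6-(methoxymethoxy)benzofuran-2-yl](3-oxobut-1-en-2-yl)methyl acetate (racemic) | CC(=O)OC(C(=C)C(C)=O)c1cc2ccc(OCOC)cc2o1
A1 | alternative 1 | 2-[3,5-bis(2-methylbut-3-en-2-yloxy)phenyl]-6-(triisopropylsilyloxy)benzofuran | C=CC(C)(C)Oc1cc(OC(C)(C)C=C)cc(-c2cc3ccc(O[Si](C(C)C)(C(C)C)C(C)C)cc3o2)c1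
A2 | alternative 1 | 4,6-bis(3-methylbut-2-enyl)-5-[6-(triisopropylsilyloxy)benzofuran-2-yl]benzene-1,3-diol | CC(C)=CCc1c(O)cc(O)c(CC=C(C)C)c1-c1cc2ccc(O[Si](C(C)C)(C(C)C)C(C)C)cc2o1
A3 | alternative 2 | 1-[3,5-bis(methoxymethoxy)-2,6-bis(3-methylbut-2-enyl)phenyl]ethanone | CC(=O)c1c(CC=C(C)C)c(OCOC)cc(OCOC)c1CC=C(C)C
A4 | alternative 2 | 2-bromo-1-iodo-4-(methoxymethoxy)benzene | COCOc1ccc(I)c(Br)c1
A5 | alternative 2 | 2-[3,5-bis(methoxymethoxy)-2,6-bis(3-methylbut-2-enyl)phenyl]-6-(methoxymethoxy)benzofuran | COCOc1ccc2cc(-c3c(CC=C(C)C)c(OCOC)cc(OCOC)c3CC=C(C)C)oc2c1
A6 | alternative 3 | 1-iodo-3,5-bis(methoxymethoxy)benzene | COCOc1cc(I)cc(OCOC)c1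
A7 | alternative 3 | tert-butyl(2-iodoethoxy)dimethylsilane | CC(C)(C)[Si](C)(C)OCCI
A8 | alternative 3 | 2-[6-(methoxymethoxy)benzofuran-2-yl]-4,4,5,5-tetramethyl-1,3,2-dioxaborolane | COCOc1ccc2cc(B3OC(C)(C)C(C)(C)O3)oc2c1
A9 | alternative 3 | 2-[2,6-bis[2-(tert-butyldimethylsilyloxy)ethyl]-3,5-bis(methoxymethoxy)phenyl]-6-(methoxymethoxy)benzofuran | COCOc1ccc2cc(-c3c(CCO[Si](C)(C)C(C)(C)C)c(OCOC)cc(OCOC)c3CCO[Si](C)(C)C(C)(C)C)oc2c1
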